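One question stood, asked of 3 flasks: how much X each held after 3.0 h.

in all of them: G 0.30 M

| run | D | remark | time |
|---|---|---|---|
| Wednesday's | 0.74 equiv | run made earlier |  |
| Saturday's | 3.1 equiv | run made earlier |  |
| green | 0.500 equiv |  | 3.0 h |
| teal | 1.20 equiv |  | 3.0 h |
| violet | 2.00 equiv |  | 3.0 h |

- Wednesday's (time / h: X / %, Q / %): 0.667: 0, 4.5; 1.33: 0.4, 8.3; 2.00: 2.2, 10.8; 2.50: 2.8, 12.1; 3.00: 3.8, 13.6
- Saturday's (time / h: X / %, Q / %): 0.667: 4.4, 16.7; 1.33: 12.6, 21.2; 2.00: 21.1, 22.5; 2.50: 27.6, 22.6; 3.00: 33.6, 22.8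

(standard deviation of a reading: 0.5 percentage points)

- X at the end, in percent of the G charged, for each flask in turn (green, teal, violet)

- what may be going on: G + D -> Q; G + D -> J; D + Q -> X; D + J -> X; G <-> L

I kept the books on D. Each Q holds one D and each X holds 2, so I defined the booked share as ([Q] + 2[X]) divided by the D charged, with all three in percent of the G charged. J went unread, so its D stayed outside these books. At 3.00 h the entries were:

Wednesday's: (13.6% + 2 × 3.8%) / 0.74 equiv = 28.6%

Saturday's: (22.8% + 2 × 33.6%) / 3.1 equiv = 29.0%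

The charges differed by a factor of 4.19, yet the two shares matched within the scatter, as a pseudo-first-order loss of D would. I therefore carried one booked share, 28.8%, to green, teal and violet at this time.

What changed with the charge was the part of the booked D that sat in X:

Wednesday's: 35.8%

Saturday's: 74.7%

Between them, this part grew as the charge to the power 0.512. Booked D times that part, halved, gave my X:

green: 2.11%

teal: 7.95%

violet: 17.2%

The forecast gave 1.9%, 8.5% and 19%, from a decision to “interpolate between the two 3 h points”.

The flasks gave 1.60%, 7.81% and 18.0%.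

    G + D → Q (k = 0.420 M⁻¹ h⁻¹)
    G + D → J (k = 0.260 M⁻¹ h⁻¹)
    D + Q → X (k = 0.530 M⁻¹ h⁻¹)
    D + J → X (k = 0.450 M⁻¹ h⁻¹)
    G ⇌ L (K = 0.230, k = 0.330 h⁻¹)

Teal at 3.00 h booked 28.6% of its D, against my 28.8%. Its J held another 9.96%, and the two entries closed on the 38.5% of D gone. Violet booked 29.3%, its J held 7.41%, and 36.7% of its D was gone. The time given held teal's X down in part: the same flask reached 39.8% of X at 30.0 h, against 7.81% at 3.00 h.

The readings were computed for substances that don't exist, noise included.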